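Remark: the (4R,6S) descriptors of the dioxane building block and the (3R,5S) descriptors of the target describe the same arrangement in space; the letters change only because the CIP ranking of the neighbours changes, so the building block has the correct absolute configuration at both centres.
Remark: the phosphonium salt is used as its bromide instead of its chloride (same ylide, spectator counter-ion), because it then comes in one step from a purchased benzylic alcohol that already carries the benzyl ether; both Wittig products are carried on as alkene mixtures since step 6 removes the geometry.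

## Structural features

The target is an acyclic C12 chain whose only ring is the benzene ring of a 4-hydroxy-3-methoxyphenyl group bonded to C1. C3 and C5 carry acetoxy groups and are the only stereocentres; they are (3R,5S), that is 1,3-syn, and the C4 methylene separates them. C6 to C12 form an unfunctionalised heptyl chain, so the two arms of the diol (arylethyl on C3, heptyl on C5) differ only far from the stereocentres. The real difficulty is therefore twofold: the absolute configuration of a syn-1,3-diol that is almost symmetric, and telling its two ends apart. The fragile groups are the two secondary acetates, which tolerate neither base, hydride nor nucleophiles, and the free phenol, which would be acylated with the alcohols and must stay masked until the acetates are in place and then be released under neutral conditions. The key step exploits that C2 to C7, with the syn oxygens on C3 and C5, are the six carbons of the statin 3,5-dihydroxy acid side chain. In its acetonide form, a cis-4,6-disubstituted 1,3-dioxane, the formyl carbon is C2 and is joined to the benzylic C1 by olefination, while the ester carbon is C7.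

## Logic of the disconnections

17 from 16. The bond cut is the O–CH2 bond between the phenolic oxygen and a benzyl group added in thought. The phenol has to be masked while the C3 and C5 hydroxyls are acylated, and a group that leaves under neutral reduction cannot disturb two acetates. The gain is that the acylation needs no selectivity; the demand is that nothing else reducible (alkene, allylic C–O) is left in 16.

16 from 15. The two acyl–oxygen bonds at C3 and C5 are cut. Both esters are the same, so they come off together and leave the diol. The forward step must acylate two secondary alcohols completely without touching the C–O bonds of the stereocentres.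

15 from 14. The diol is closed in thought to an isopropylidene acetal (two O–CMe2 bonds). This is the form in which the syn pair is bought and in which it is inert to ylides, hydride and hydrogenation. The forward hydrolysis must cleave only at the acetal carbon and spare the benzyl ether.

14 from 13. No skeletal bond is cut; C1–C2 and C7–C8 are dehydrogenated in thought so that both become olefination sites, and one reduction then serves two C–C bond formations. The demand is heavy for a simple step: both alkenes must be saturated while the benzyl ether and the allylic C3–O bond survive. It must also precede acetal opening, because a free carbinol next to an electron-rich styrene would ionise in acid, and an allylic acetate there would be lost on hydrogenation.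

13 from 9 and 10 (through 11 and 12). The C7=C8 bond is cut. This removes the five terminal carbons as a simple phosphonium salt and leaves an aldehyde at C7. The forward olefination has to be faster than β-elimination of the C5 oxygen; the alkene geometry is of no concern.

9 from 7 (through 8). Only the oxidation level of C7 changes, from aldehyde back to tert-butyl ester. The ester keeps C7 inert while C2 reacts as an aldehyde, and it is the purchased form of this end. The forward reduction must halt at the aldehyde.

7 from 2 and 4 (through 5 and 6). The C1=C2 bond is cut; this is the strategic cut. It divides the molecule into the aromatic part and a six-carbon piece that holds both stereocentres and already has two different ends, so both main problems disappear at once. The forward step must not epimerise the centre next to the formyl group and must leave the ester alone.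

4 from 3. The C2 carbonyl is taken back to the primary alcohol, the stable commercial form. The forward oxidation must stop at the aldehyde and be mild enough for an α-alkoxy aldehyde.

2 from 1. The benzylic C–P bond is cut, leaving a purchased benzylic alcohol that already carries the benzyl ether. One step replaces a longer sequence from simpler aromatic precursors; the forward substitution must not cleave the ether.

## Other disconnections considered

Alternative 1: The C5–O bond is cut and the oxygen is moved in thought to C7, so the precursor is the allylic diol A2 with a fixed C3 carbinol, a C5=C6 double bond and a C7 hydroxyl of either configuration.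
- Forward key step: Re2O7 would shuttle the hydroxyl between C7 and C5 through allylic perrhenate esters ([3,3] shift). Benzaldehyde dimethyl acetal A3 would capture only the C5 isomer whose oxygen is syn to that at C3, because only that one fits the all-equatorial 2,4,6-cis-1,3-dioxane A1.
- In its favour: only C3 has to be made by asymmetric synthesis (for instance an asymmetric allylation), C5 is derived from it under thermodynamic control, the C7 carbinol may be racemic, and A2 is open to a convergent cross-metathesis with second-generation Grubbs catalyst.
- Against it here: the selectivity is an equilibrium property and depends on full reversibility of both transposition and acetalisation. The strongly Lewis-acidic rhenium oxide must be tolerated by an electron-rich aryl benzyl ether. After A1, the C6=C7 alkene (allylic to an acetal oxygen) must still be saturated and the benzylidene acetal removed while the phenol stays masked; the acetal and the aryl benzyl ether answer to the same hydrogenolysis, so the end game would be no shorter than that from 13.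
- Comparison: on structure, the chosen plan brings both centres in the purchased ring of 3 and creates none, whereas A1 creates one by relay. On mechanism, a reversible sigmatropic shift with thermodynamic trapping stands against an irreversible olefination with no stereochemical event, so the chosen route carries less stereochemical risk. On step economy the two are about equal. Alternative 1 is the better plan in flexibility, since either enantiomer follows from the choice of allylation reagent, and in atom economy, since it avoids two equivalents of phosphine oxide.

Alternative 2: The C3–C4 bond is cut.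
- Forward key step: the carbamate A6 would be deprotonated enantioselectively next to oxygen (s-BuLi, chiral diamine). The carbanion would add to the less hindered primary boron of the 1,2-bis(boronic ester) A5, itself from enantioselective diboration of a terminal alkene with a zerovalent platinum catalyst. 1,2-Migration of C4 from boron to C3 with loss of the carbamate would give the 1,3-bis(boronic ester) A4; oxidation of both C–B bonds with retention, acetylation and desilylation would finish.
- In its favour: the chain is joined at its centre in a fully convergent way, both stereocentres are under reagent or catalyst control so any stereoisomer is available, no alkene has to be hydrogenated, the phenol can carry a silyl group without conflict, and the count is about six to seven steps.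
- Against it here: the diastereomeric purity of an acyclic 1,3-diol would be the product of two independent enantioselective operations, and a minor diastereomer of so flexible a chain is hard to remove. The step needs a stoichiometric chiral diamine, strict primary-over-secondary boron selectivity and a 1,2-shift that outruns reversal of the boronate complex. The final fluoride-mediated desilylation must be buffered to protect the acetates.
- Comparison: in step economy, convergence and stereochemical generality alternative 2 is better than the chosen plan. In mechanism both are well defined, but the chosen plan has no stereo-determining step at all, because both centres sit in the cis-dioxane of 3, whose integrity is easy to check. In robustness of the individual operations and cost of the chiral source the chosen plan is ahead.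

Alternative 3: The C3–O bond is cut and the acetate is placed on the benzylic C1 with the alkene at C2=C3, which gives A8.
- Forward key step: PdCl2(MeCN)2 (divalent palladium) would coordinate the alkene, the carbonyl oxygen of the C1 acetate would attack C3 to form a six-membered acetoxonium ring, and opening at C1 would complete a suprafacial 1,3-shift to A7. Conjugation with the arene is the thermodynamic sink and the configuration at C1 is transferred to C3.
- In its favour: both acetates are in place before the key step, so no acetylation follows. A single hydrogenation over Pd/C could saturate C1=C2 and free the phenol from its benzyl carbonate, which would be the shortest end game of all plans and better than the four steps from 13 to 17.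
- Against it here: two stereocentres (C1 and C5) need separate asymmetric steps, and C1 is only a relay centre. The chirality transfer holds only while the benzylic acetate does not ionise, which an oxygen-substituted arene encourages (the carbonate is there to damp this). A7 is a cinnamyl-type acetate, open to ionisation and to C–O hydrogenolysis in the final reduction. The aryl carbonate restricts the nucleophiles and bases usable in building A8.
- Comparison: on structure, the chosen plan takes the pair of centres from one ring of fixed configuration, while the alternative builds two centres and transfers one. On mechanism, a stereospecific but fragile rearrangement of an ionisable substrate stands against an olefination without stereochemical consequence. On step economy the alternative is better after the key step, but the asymmetric steps before it bring the total to about the same.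

Key step: step 3

## Route

Step 1
Reactants: 1 (4-benzyloxy-3-methoxyphenyl)methanol
Product: 2 (4-benzyloxy-3-methoxybenzyl)triphenylphosphonium bromide
Conditions: PPh3·HBr, MeCN, reflux
Reagents that add atoms: triphenylphosphine hydrobromide, [Br-].c1ccc(cc1)[PH+](c1ccccc1)c1ccccc1
Why: Direct phosphonium salt formation from a benzylic alcohol (acid-mediated substitution by triphenylphosphine); the para-alkoxy group makes the protonated benzylic carbon highly reactive, and the weakly acidic salt should leave the aryl benzyl ether intact.

Step 2
Reactants: 3 tert-butyl 2-[(4R,6S)-6-(hydroxymethyl)-2,2-dimethyl-1,3-dioxan-4-yl]acetate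
Product: 4 tert-butyl 2-[(4R,6S)-6-formyl-2,2-dimethyl-1,3-dioxan-4-yl]acetate
Conditions: TEMPO (cat.), KBr (cat.), NaOCl, NaHCO3, CH2Cl2/H2O, 0 °C
Reagents that add atoms: none
Why: Anelli oxidation (TEMPO-mediated hypochlorite oxidation) of a primary alcohol to the aldehyde under buffered two-phase conditions, mild enough for the α-alkoxy centre, the acetonide and the tert-butyl ester; the aldehyde is used at once.

Step 3
Reactants: 2 (4-benzyloxy-3-methoxybenzyl)triphenylphosphonium bromide; 4 tert-butyl 2-[(4R,6S)-6-formyl-2,2-dimethyl-1,3-dioxan-4-yl]acetate
Product: 7 tert-butyl 2-[(4R,6S)-6-[2-(4-benzyloxy-3-methoxyphenyl)ethenyl]-2,2-dimethyl-1,3-dioxan-4-yl]acetate (E/Z mixture), via benzylidene ylide 5 (not isolated), via oxaphosphetane 6 (not isolated)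
Conditions: 2 (1.15 equiv), NaN(SiMe3)2 (1.1 equiv), THF, 0 °C; then 4, −78 → 0 °C
Reagents that add atoms: none
Why: Wittig olefination of an α-alkoxy aldehyde with a semi-stabilised benzylic ylide; the closest known reaction type is the coupling of arylmethyl and heteroarylmethyl phosphonium ylides with this class of dioxanyl aldehyde. The amide base deprotonates 2 at the benzylic carbon to give ylide 5, which adds to the formyl group of 4 in a [2+2] manner to oxaphosphetane 6; cycloreversion expels Ph3P=O and leaves the C1=C2 double bond. No ring is closed and no stereocentre is created, so the step needs only chemoselectivity and retention of the existing centres. The ylide attacks the aldehyde far faster than the hindered tert-butyl ester, which is why C7 is carried at the ester level. The centre at risk is dioxane C6 (target C3), next to the formyl group: the ylide is pre-formed with a slight deficit of base so that no free amide remains, its benzylic carbanion is only weakly basic, and the aldehyde is added at −78 °C, so carbonyl addition should outrun enolisation. The cis-dioxane is also the more stable diastereomer (both substituents equatorial), so there is no thermodynamic drive to epimerise. E/Z selectivity is not needed because step 6 saturates the alkene.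

Step 4
Reactants: 7 tert-butyl 2-[(4R,6S)-6-[2-(4-benzyloxy-3-methoxyphenyl)ethenyl]-2,2-dimethyl-1,3-dioxan-4-yl]acetate
Product: 9 2-[(4R,6S)-6-[2-(4-benzyloxy-3-methoxyphenyl)ethenyl]-2,2-dimethyl-1,3-dioxan-4-yl]acetaldehyde, via aluminium hemiacetal 8 (not isolated)
Conditions: i-Bu2AlH (1.1 equiv), CH2Cl2, −78 °C; MeOH, then aq. potassium sodium tartrate (KNaC4H4O6)
Reagents that add atoms: none
Why: Partial reduction of an ester with i-Bu2AlH; hydride addition gives the tetrahedral aluminium hemiacetal 8, which should persist at −78 °C (bulky tert-butoxy group, chelation by the β ring oxygen) and release the aldehyde only on aqueous work-up. The stereocentres are not involved.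

Step 5
Reactants: 9 2-[(4R,6S)-6-[2-(4-benzyloxy-3-methoxyphenyl)ethenyl]-2,2-dimethyl-1,3-dioxan-4-yl]acetaldehyde; 10 pentyltriphenylphosphonium bromide
Product: 13 (4S,6S)-4-[2-(4-benzyloxy-3-methoxyphenyl)ethenyl]-6-(hept-2-enyl)-2,2-dimethyl-1,3-dioxane (alkene isomers), via pentylidene ylide 11 (not isolated), via oxaphosphetane 12 (not isolated)
Conditions: 10 (1.3 equiv), NaN(SiMe3)2 (1.25 equiv), THF, 0 °C; then 9, −78 °C → rt
Reagents that add atoms: none
Why: Wittig olefination with a non-stabilised ylide forms C7=C8 (mainly Z under lithium-free conditions, which is irrelevant here); at −78 °C addition of the ylide to the unhindered aldehyde should be faster than enolisation, so the β-oxygen is not eliminated.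

Step 6
Reactants: 13 (4S,6S)-4-[2-(4-benzyloxy-3-methoxyphenyl)ethenyl]-6-(hept-2-enyl)-2,2-dimethyl-1,3-dioxane
Product: 14 (4R,6S)-4-[2-(4-benzyloxy-3-methoxyphenyl)ethyl]-6-heptyl-2,2-dimethyl-1,3-dioxane
Conditions: H2 (1 atm), PtO2 (cat.), EtOAc, rt
Reagents that add atoms: none
Why: Heterogeneous catalytic hydrogenation; PtO2 should saturate both disubstituted alkenes at 1 atm while platinum, unlike palladium, is slow to cleave aryl benzyl ethers and allylic C–O bonds in a neutral solvent. The reaction is stopped after two equivalents of H2; no stereocentre is touched.

Step 7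
Reactants: 14 (4R,6S)-4-[2-(4-benzyloxy-3-methoxyphenyl)ethyl]-6-heptyl-2,2-dimethyl-1,3-dioxane
Product: 15 (3R,5S)-1-(4-benzyloxy-3-methoxyphenyl)dodecane-3,5-diol
Conditions: 1 M aq. HCl, THF, rt
Reagents that add atoms: none
Why: Acid-catalysed acetal hydrolysis; only the bonds at the acetal carbon break, so the C–O bonds at C3 and C5 and their configuration are retained, and the aryl benzyl ether is stable to dilute acid.

Step 8
Reactants: 15 (3R,5S)-1-(4-benzyloxy-3-methoxyphenyl)dodecane-3,5-diol
Product: 16 (3R,5S)-1-(4-benzyloxy-3-methoxyphenyl)dodecane-3,5-diyl diacetate
Conditions: Ac2O, pyridine, DMAP (cat.), CH2Cl2, 0 °C → rt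
Reagents that add atoms: acetic anhydride, CC(=O)OC(C)=O
Why: DMAP-catalysed acylation esterifies both secondary alcohols at oxygen with retention; the phenol is still masked, so no chemoselectivity is required.

Step 9
Reactants: 16 (3R,5S)-1-(4-benzyloxy-3-methoxyphenyl)dodecane-3,5-diyl diacetate
Product: 17 (3R,5S)-1-(4-hydroxy-3-methoxyphenyl)dodecane-3,5-diyl diacetate
Conditions: H2 (1 atm), 10% Pd/C, EtOAc, rt
Reagents that add atoms: none
Why: Hydrogenolysis of an aryl benzyl ether over Pd/C under neutral conditions; secondary alkyl acetates, the aryl methyl ether and the saturated chain are inert, so the phenol is released without acyl loss or migration.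

## Compound list

1 | (4-benzyloxy-3-methoxyphenyl)methanol | COc1cc(CO)ccc1OCc1ccccc1 | starting material
2 | (4-benzyloxy-3-methoxybenzyl)triphenylphosphonium bromide | COc1cc(C[P+](c2ccccc2)(c2ccccc2)c2ccccc2)ccc1OCc1ccccc1.[Br-] | intermediate
3 | tert-butyl 2-[(4R,6S)-6-(hydroxymethyl)-2,2-dimethyl-1,3-dioxan-4-yl]acetate | CC(C)(C)OC(=O)C[C@H]1C[C@@H](CO)OC(C)(C)O1 | starting material
4 | tert-butyl 2-[(4R,6S)-6-formyl-2,2-dimethyl-1,3-dioxan-4-yl]acetate | CC(C)(C)OC(=O)C[C@H]1C[C@@H](C=O)OC(C)(C)O1 | intermediate
5 | benzylidene ylide (not isolated): (4-benzyloxy-3-methoxybenzylidene)triphenylphosphorane | COc1cc(C=P(c2ccccc2)(c2ccccc2)c2ccccc2)ccc1OCc1ccccc1 | intermediate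
6 | oxaphosphetane (not isolated): tert-butyl 2-[(4R,6S)-6-[3-(4-benzyloxy-3-methoxyphenyl)-2,2,2-triphenyl-1,2λ5-oxaphosphetan-4-yl]-2,2-dimethyl-1,3-dioxan-4-yl]acetate (ring diastereomers) | CC(C)(C)OC(=O)C[C@H]1C[C@@H](C2OP(c3ccccc3)(c3ccccc3)(c3ccccc3)C2c2ccc(OCc3ccccc3)c(OC)c2)OC(C)(C)O1 | intermediate
7 | tert-butyl 2-[(4R,6S)-6-[2-(4-benzyloxy-3-methoxyphenyl)ethenyl]-2,2-dimethyl-1,3-dioxan-4-yl]acetate (E/Z mixture) | CC(C)(C)OC(=O)C[C@H]1C[C@@H](C=Cc2ccc(OCc3ccccc3)c(OC)c2)OC(C)(C)O1 | intermediate
8 | aluminium hemiacetal (not isolated): [1-tert-butoxy-2-[(4R,6S)-6-[2-(4-benzyloxy-3-methoxyphenyl)ethenyl]-2,2-dimethyl-1,3-dioxan-4-yl]ethoxy]bis(2-methylpropyl)aluminium (hemiacetal carbon unassigned) | CC(C)C[Al](CC(C)C)OC(C[C@H]1C[C@@H](C=Cc2ccc(OCc3ccccc3)c(OC)c2)OC(C)(C)O1)OC(C)(C)C | intermediate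
9 | 2-[(4R,6S)-6-[2-(4-benzyloxy-3-methoxyphenyl)ethenyl]-2,2-dimethyl-1,3-dioxan-4-yl]acetaldehyde (E/Z mixture) | O=CC[C@H]1C[C@@H](C=Cc2ccc(OCc3ccccc3)c(OC)c2)OC(C)(C)O1 | intermediate
10 | pentyltriphenylphosphonium bromide | CCCCC[P+](c1ccccc1)(c1ccccc1)c1ccccc1.[Br-] | starting material
11 | pentylidene ylide (not isolated): pentylidenetriphenylphosphorane | CCCCC=P(c1ccccc1)(c1ccccc1)c1ccccc1 | intermediate
12 | oxaphosphetane (not isolated): (4S,6R)-4-[2-(4-benzyloxy-3-methoxyphenyl)ethenyl]-6-[(3-butyl-2,2,2-triphenyl-1,2λ5-oxaphosphetan-4-yl)methyl]-2,2-dimethyl-1,3-dioxane (ring diastereomers) | CCCCC1C(C[C@H]2C[C@@H](C=Cc3ccc(OCc4ccccc4)c(OC)c3)OC(C)(C)O2)OP1(c1ccccc1)(c1ccccc1)c1ccccc1 | intermediate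
13 | (4S,6S)-4-[2-(4-benzyloxy-3-methoxyphenyl)ethenyl]-6-(hept-2-enyl)-2,2-dimethyl-1,3-dioxane (alkene isomers) | CCCCC=CC[C@H]1C[C@@H](C=Cc2ccc(OCc3ccccc3)c(OC)c2)OC(C)(C)O1 | intermediate
14 | (4R,6S)-4-[2-(4-benzyloxy-3-methoxyphenyl)ethyl]-6-heptyl-2,2-dimethyl-1,3-dioxane | CCCCCCC[C@H]1C[C@@H](CCc2ccc(OCc3ccccc3)c(OC)c2)OC(C)(C)O1 | intermediate
15 | (3R,5S)-1-(4-benzyloxy-3-methoxyphenyl)dodecane-3,5-diol | CCCCCCC[C@H](O)C[C@@H](CCc1ccc(OCc2ccccc2)c(OC)c1)O | intermediate
16 | (3R,5S)-1-(4-benzyloxy-3-methoxyphenyl)dodecane-3,5-diyl diacetate | CCCCCCC[C@H](OC(C)=O)C[C@@H](CCc1ccc(OCc2ccccc2)c(OC)c1)OC(C)=O | intermediate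
17 | (3R,5S)-1-(4-hydroxy-3-methoxyphenyl)dodecane-3,5-diyl diacetate | CCCCCCC[C@@H](C[C@@H](CCc1ccc(O)c(OC)c1)OC(C)=O)OC(C)=O | target

## Step count and least certain steps

Total steps: 9. Longest linear sequence: 8 steps (3 to 17 through steps 2 to 9; the arm from 1 through steps 1 and 3 to 9 is equally long).

Step 3 (key step). The most likely failure is loss of configuration at the carbon next to the formyl group of 4 through enolisation by the ylide or by traces of amide base, which would turn the syn pair into a syn/anti mixture. Incomplete conversion is also possible if 4 has hydrated or oligomerised before use. The fallback reverses the polarity of the same C1=C2 olefination (Julia–Kocienski), so that the chiral fragment never carries an epimerisable aldehyde. It sets out from 3 and comes back at 7. A Mitsunobu reaction of 3 (PPh3, DIAD, 1-phenyl-1H-tetrazole-5-thiol, THF) would give tert-butyl 2-[(4R,6S)-2,2-dimethyl-6-[(1-phenyl-1H-tetrazol-5-yl)sulfanylmethyl]-1,3-dioxan-4-yl]acetate F1. Oxidation (mCPBA, NaHCO3, CH2Cl2) would give tert-butyl 2-[(4R,6S)-2,2-dimethyl-6-[(1-phenyl-1H-tetrazol-5-yl)sulfonylmethyl]-1,3-dioxan-4-yl]acetate F2. The anion of F2 (NaN(SiMe3)2, THF, −78 °C) would then be combined with 4-benzyloxy-3-methoxybenzaldehyde F3 (purchased, or from 1 with MnO2) to give 7.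

Step 4. The most likely failure is over-reduction to the primary alcohol, or stalled conversion of the hindered tert-butyl ester, because the tetrahedral intermediate either collapses before the quench or forms too slowly at −78 °C. The fallback separates reduction and oxidation; it sets out from 7 and comes back at 9. LiAlH4 (THF, 0 °C) would reduce 7 fully to 2-[(4S,6S)-6-[2-(4-benzyloxy-3-methoxyphenyl)ethenyl]-2,2-dimethyl-1,3-dioxan-4-yl]ethanol F4, and Dess–Martin periodinane (NaHCO3, CH2Cl2) would oxidise F4 to 9.

Step 5. The most likely failure is β-elimination of the ring oxygen through the enolate of 9, or plain enolisation, under the strongly basic non-stabilised ylide 11. The fallback forms the C7–C8 bond as a single bond by sp3–sp3 coupling and needs no aldehyde; it sets out from 7 and comes back at 14. Reduction of 7 with LiAlH4 as above would give 2-[(4S,6S)-6-[2-(4-benzyloxy-3-methoxyphenyl)ethenyl]-2,2-dimethyl-1,3-dioxan-4-yl]ethanol F4. TsCl in pyridine would give 2-[(4S,6S)-6-[2-(4-benzyloxy-3-methoxyphenyl)ethenyl]-2,2-dimethyl-1,3-dioxan-4-yl]ethyl 4-methylbenzenesulfonate F5. Pentylmagnesium bromide with catalytic Li2CuCl4 (THF, −20 → 0 °C) would displace the tosylate to give (4S,6S)-4-[2-(4-benzyloxy-3-methoxyphenyl)ethenyl]-6-heptyl-2,2-dimethyl-1,3-dioxane F6. The conditions of step 6 would then saturate the remaining styrene to give 14.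

Step 6. The most likely failure is hydrogenolysis competing with hydrogenation: premature loss of the benzyl group, or cleavage of the allylic C3–O bond of the dioxane before the styrene is saturated. The fallback replaces catalytic hydrogenation by a non-catalytic diimide reduction (2-nitrobenzenesulfonylhydrazide, Et3N, CH2Cl2, rt), which transfers H2 to C=C bonds in a concerted way and cannot cleave C–O bonds. It sets out from 13 and comes back at 14 and makes no new compound.

## Further compounds

F1 | step 3 | tert-butyl 2-[(4R,6S)-2,2-dimethyl-6-[(1-phenyl-1H-tetrazol-5-yl)sulfanylmethyl]-1,3-dioxan-4-yl]acetate | CC(C)(C)OC(=O)C[C@H]1C[C@@H](CSc2nnnn2-c2ccccc2)OC(C)(C)O1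
F2 | step 3 | tert-butyl 2-[(4R,6S)-2,2-dimethyl-6-[(1-phenyl-1H-tetrazol-5-yl)sulfonylmethyl]-1,3-dioxan-4-yl]acetate | CC(C)(C)OC(=O)C[C@H]1C[C@@H](CS(=O)(=O)c2nnnn2-c2ccccc2)OC(C)(C)O1
F3 | step 3 | 4-benzyloxy-3-methoxybenzaldehyde | COc1cc(C=O)ccc1OCc1ccccc1
F4 | step 4 | 2-[(4S,6S)-6-[2-(4-benzyloxy-3-methoxyphenyl)ethenyl]-2,2-dimethyl-1,3-dioxan-4-yl]ethanol | OCC[C@H]1C[C@@H](C=Cc2ccc(OCc3ccccc3)c(OC)c2)OC(C)(C)O1
F5 | step 5 | 2-[(4S,6S)-6-[2-(4-benzyloxy-3-methoxyphenyl)ethenyl]-2,2-dimethyl-1,3-dioxan-4-yl]ethyl 4-methylbenzenesulfonate | Cc1ccc(cc1)S(=O)(=O)OCC[C@H]1C[C@@H](C=Cc2ccc(OCc3ccccc3)c(OC)c2)OC(C)(C)O1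
F6 | step 5 | (4S,6S)-4-[2-(4-benzyloxy-3-methoxyphenyl)ethenyl]-6-heptyl-2,2-dimethyl-1,3-dioxane | CCCCCCC[C@H]1C[C@@H](C=Cc2ccc(OCc3ccccc3)c(OC)c2)OC(C)(C)O1
F0 | step 6 | none | none
A1 | alternative 1 | (2R,4R,6R)-4-[2-(4-benzyloxy-3-methoxyphenyl)ethyl]-6-[(E)-hept-1-enyl]-2-phenyl-1,3-dioxane (2,4,6-cis) | CCCCC/C=C/[C@H]1C[C@@H](CCc2ccc(OCc3ccccc3)c(OC)c2)O[C@@H](c2ccccc2)O1
A2 | alternative 1 | (3R,5E)-1-(4-benzyloxy-3-methoxyphenyl)dodec-5-ene-3,7-diol (C7 epimers) | CCCCCC(O)/C=C/C[C@H](O)CCc1ccc(OCc2ccccc2)c(OC)c1
A3 | alternative 1 | benzaldehyde dimethyl acetal | COC(OC)c1ccccc1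
A4 | alternative 2 | (3R,5S)-1-(3-methoxy-4-triisopropylsilyloxyphenyl)dodecane-3,5-diyl bis(pinacol boronate) | CCCCCCC[C@@H](C[C@@H](CCc1ccc(O[Si](C(C)C)(C(C)C)C(C)C)c(OC)c1)B1OC(C)(C)C(C)(C)O1)B1OC(C)(C)C(C)(C)O1
A5 | alternative 2 | (2R)-nonane-1,2-diyl bis(pinacol boronate) | CCCCCCC[C@@H](CB1OC(C)(C)C(C)(C)O1)B1OC(C)(C)C(C)(C)O1
A6 | alternative 2 | 3-(3-methoxy-4-triisopropylsilyloxyphenyl)propyl N,N-diisopropylcarbamate | CC(C)N(C(C)C)C(=O)OCCCc1ccc(O[Si](C(C)C)(C(C)C)C(C)C)c(OC)c1
A7 | alternative 3 | (1E,3S,5S)-1-[4-(benzyloxycarbonyloxy)-3-methoxyphenyl]dodec-1-ene-3,5-diyl diacetate | CCCCCCC[C@@H](C[C@@H](/C=C/c1ccc(OC(=O)OCc2ccccc2)c(OC)c1)OC(C)=O)OC(C)=O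
A8 | alternative 3 | (1S,2E,5S)-1-[4-(benzyloxycarbonyloxy)-3-methoxyphenyl]dodec-2-ene-1,5-diyl diacetate | CCCCCCC[C@@H](C/C=C/[C@H](OC(C)=O)c1ccc(OC(=O)OCc2ccccc2)c(OC)c1)OC(C)=O
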